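The plan disconnects ring A of the flavone at the C5–C4a bond and traces C5–C8 to a squaric-acid-derived 3-alkoxycyclobutenedione joined through the future C8 to a preformed 3-prenyloxy-2-aryl-4-pyranone (rings C and B). The key step exploits the para pair 5-OH/8-OMe on ring A, flanked by O7, unsubstituted C6 and O1 on C8a: this hydroquinone monoether pattern arises in one thermal operation, ring opening of the cyclobutenone to a dienylketene and six-electron closure onto the pyranone C=C bond. Its precursor is the 4-methoxy-4-(4-oxopyran-2-yl)-3-[2-(trimethylsilyl)ethoxy]cyclobutenone obtained by adding the C6-lithiated pyranone to the cyclobutenedione and methylating the alkoxide.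

Key step: step 9

Remark: pyromeconic acid (6) and the phenol pinacol boronate (10) are taken as purchased; every compound with one stereocenter (4, 14, 15, 17, F3) is racemic, one enantiomer being drawn.

Step 1
Reactants: 1 squaric acid (3,4-dihydroxycyclobut-3-ene-1,2-dione)
Product: 2 3,4-dichlorocyclobut-3-ene-1,2-dione (squaryl dichloride)
Conditions: (COCl)2 (2.2 equiv), DMF (cat.), CH2Cl2, 40 °C
Reagents that add atoms: oxalyl chloride, O=C(Cl)C(=O)Cl
Why: DMF-catalysed (Vilsmeier-type) chlorodehydroxylation with oxalyl chloride converts the two vinylogous carboxylic acid hydroxyls of squaric acid into vinylogous acid chlorides, the standard preparation of squaryl dichloride.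

Step 2
Reactants: 2 3,4-dichlorocyclobut-3-ene-1,2-dione
Product: 3 3,4-bis[2-(trimethylsilyl)ethoxy]cyclobut-3-ene-1,2-dione
Conditions: Me3SiCH2CH2OH (2.1 equiv), 2,6-lutidine, CH2Cl2, −20 °C to rt
Reagents that add atoms: 2-(trimethylsilyl)ethanol, OCC[Si](C)(C)C
Why: Each chloride sits on the β-carbon of an enone and should be displaced by the primary alcohol through addition–elimination (vinylogous acyl substitution), the hindered pyridine base trapping HCl so that the acid-sensitive silylethyl groups survive.

Step 3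
Reactants: 3 3,4-bis[2-(trimethylsilyl)ethoxy]cyclobut-3-ene-1,2-dione
Product: 5 3-[2-(trimethylsilyl)ethoxy]cyclobut-3-ene-1,2-dione, via hydroxycyclobutenone 4 (not isolated)
Conditions: LiAlH(Ot-Bu)3 (1.05 equiv), THF, −78 to −20 °C; then aq HCl, CH2Cl2, 0 °C to rt
Reagents that add atoms: water, O
Why: The bulky hydride should stop after 1,2-reduction of one of the two equivalent carbonyls, and acid then ionises the allylic hydroxyl of 4 (racemic, its stereocenter becoming sp2) so that water adds at the alkoxy-stabilised cation terminus and one silylethanol is expelled, which is the known reduction–hydrolytic 1,3-carbonyl transposition route from dialkyl squarates to 3-alkoxycyclobutene-1,2-diones.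

Step 4
Reactants: 6 pyromeconic acid (3-hydroxy-4H-pyran-4-one)
Product: 7 2-bromo-3-hydroxy-4H-pyran-4-one
Conditions: NBS (1.0 equiv), MeCN, 0 °C to rt
Reagents that add atoms: N-bromosuccinimide, O=C1CCC(=O)N1Br
Why: Electrophilic bromination of the enolic 3-hydroxy-4-pyranone should occur at C2, the enol β-carbon ortho to the hydroxyl, which is the site at which pyromeconic and kojic acid take up electrophiles.

Step 5
Reactants: 7 2-bromo-3-hydroxy-4H-pyran-4-one; 8 prenyl bromide (1-bromo-3-methylbut-2-ene)
Product: 9 2-bromo-3-[(3-methylbut-2-en-1-yl)oxy]-4H-pyran-4-one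
Conditions: K2CO3, DMF, rt
Reagents that add atoms: none
Why: Williamson etherification, in which the acidic enolic hydroxyl is deprotonated by carbonate and alkylated on oxygen by the allylic bromide (SN2), C-alkylation being blocked by the bromine at C2.

Step 6
Reactants: 10 4-(4,4,5,5-tetramethyl-1,3,2-dioxaborolan-2-yl)phenol; 8 prenyl bromide
Product: 11 4,4,5,5-tetramethyl-2-{4-[(3-methylbut-2-en-1-yl)oxy]phenyl}-1,3,2-dioxaborolane
Conditions: K2CO3, acetone, 55 °C
Reagents that add atoms: none
Why: Williamson etherification of the phenol under mild carbonate conditions that the pinacol boronate tolerates.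

Step 7
Reactants: 9 2-bromo-3-[(3-methylbut-2-en-1-yl)oxy]-4H-pyran-4-one; 11 4,4,5,5-tetramethyl-2-{4-[(3-methylbut-2-en-1-yl)oxy]phenyl}-1,3,2-dioxaborolane
Product: 12 3-[(3-methylbut-2-en-1-yl)oxy]-2-{4-[(3-methylbut-2-en-1-yl)oxy]phenyl}-4H-pyran-4-one
Conditions: Pd(dppf)Cl2 (cat.), K3PO4, 1,4-dioxane/H2O, 80 °C
Reagents that add atoms: none
Why: Suzuki–Miyaura coupling, in which the bromide on the β-carbon of the pyranone enone undergoes fast oxidative addition to zerovalent palladium, while the chelating dppf ligand and moderate temperature should keep the catalyst from ionising the prenyl ethers.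

Step 8
Reactants: 12 3-[(3-methylbut-2-en-1-yl)oxy]-2-{4-[(3-methylbut-2-en-1-yl)oxy]phenyl}-4H-pyran-4-one; 5 3-[2-(trimethylsilyl)ethoxy]cyclobut-3-ene-1,2-dione
Product: 15 4-methoxy-4-{5-[(3-methylbut-2-en-1-yl)oxy]-6-{4-[(3-methylbut-2-en-1-yl)oxy]phenyl}-4-oxo-4H-pyran-2-yl}-3-[2-(trimethylsilyl)ethoxy]cyclobut-2-en-1-one (racemic), via 6-lithiopyranone 13 (not isolated), via lithium alkoxide 14 (not isolated)
Conditions: lithium 2,2,6,6-tetramethylpiperidide (LiTMP, from 2,2,6,6-tetramethylpiperidine and n-BuLi, 1.05 equiv), THF, −78 °C; cannulation into 5 (1.2 equiv), THF, −78 °C; then MeOTf (1.2 equiv), −78 to −20 °C; aq NaHCO3 quench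
Reagents that add atoms: methyl trifluoromethanesulfonate, COS(=O)(=O)C(F)(F)F
Why: The hindered lithium amide should remove the C6 proton of 12 (sp2 C–H next to the ring oxygen, as in the C2 lithiation of chromones) without adding to the pyranone, the lithiopyranone 13 should add 1,2 to the carbonyl of 5 that lies next to the alkoxy-bearing carbon and is not deactivated as a vinylogous ester, and methyl triflate O-methylates alkoxide 14 at low temperature; the new quaternary stereocenter forms without control (racemate) and is erased in step 9.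

Step 9
Reactants: 15 4-methoxy-4-{5-[(3-methylbut-2-en-1-yl)oxy]-6-{4-[(3-methylbut-2-en-1-yl)oxy]phenyl}-4-oxo-4H-pyran-2-yl}-3-[2-(trimethylsilyl)ethoxy]cyclobut-2-en-1-one
Product: 18 5-hydroxy-8-methoxy-3-[(3-methylbut-2-en-1-yl)oxy]-2-{4-[(3-methylbut-2-en-1-yl)oxy]phenyl}-7-[2-(trimethylsilyl)ethoxy]-4H-chromen-4-one, via dienylketene 16 (not isolated), via 4aH-dienone 17 (not isolated)
Conditions: toluene (degassed, 0.02 M), 110 °C, argon
Reagents that add atoms: none
Why: Heating should trigger conrotatory four-electron opening of the cyclobutenone C1–C4 bond to dienylketene 16, the C4 methoxy donor rotating outward so that the pyranonyl group lies cis to the ketene. Disrotatory six-electron electrocyclisation then joins the ketene carbon (future C5) to the pyranone CH next to the carbonyl (future C4a), and enolisation of dienone 17 to the chelated 5-hydroxyl aromatises ring A. The closest known reaction type is the Moore ring expansion of 4-alkenyl- and 4-heteroaryl-4-alkoxycyclobutenones to hydroquinone monoethers. Ring A is closed in a 6π electrocyclic mode (six-membered carbocycle, one new C–C bond); the only stereocenters involved, the quaternary carbon of 15 and C4a of 17, are transient and end as sp2 carbons, so none needs control. The selectivity required is the sense of rotation, which the oxygen lone pairs of the methoxy group should secure, while the positions of all four ring A oxygens are fixed by the connectivity of 15. Neutral conditions at 110 °C should leave both prenyl ethers and the silylethyl ether untouched.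

Step 10
Reactants: 18 5-hydroxy-8-methoxy-3-[(3-methylbut-2-en-1-yl)oxy]-2-{4-[(3-methylbut-2-en-1-yl)oxy]phenyl}-7-[2-(trimethylsilyl)ethoxy]-4H-chromen-4-one
Product: 19 5,7-dihydroxy-8-methoxy-3-[(3-methylbut-2-en-1-yl)oxy]-2-{4-[(3-methylbut-2-en-1-yl)oxy]phenyl}-4H-chromen-4-one (target)
Conditions: CsF, DMF, 60 °C; then dilute aq HCl, 0 °C
Reagents that add atoms: none
Why: Fluoride attacks silicon and triggers β-elimination (fluoride-induced fragmentation of a 2-(trimethylsilyl)ethyl ether), releasing ethylene and the 7-phenoxide, a good leaving group as a vinylogous carboxylate, while the prenyl ethers, the methyl ether and the chelated 5-hydroxyl are inert to fluoride.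

Compound list
1 | squaric acid (3,4-dihydroxycyclobut-3-ene-1,2-dione) | O=C1C(=O)C(O)=C1O | starting material
2 | 3,4-dichlorocyclobut-3-ene-1,2-dione (squaryl dichloride) | O=C1C(=O)C(Cl)=C1Cl | intermediate
3 | 3,4-bis[2-(trimethylsilyl)ethoxy]cyclobut-3-ene-1,2-dione | O=C1C(=O)C(OCC[Si](C)(C)C)=C1OCC[Si](C)(C)C | intermediate
4 | 4-hydroxy-2,3-bis[2-(trimethylsilyl)ethoxy]cyclobut-2-en-1-one (racemic, one enantiomer drawn; not isolated) | O=C1C(OCC[Si](C)(C)C)=C(OCC[Si](C)(C)C)[C@H]1O | intermediate
5 | 3-[2-(trimethylsilyl)ethoxy]cyclobut-3-ene-1,2-dione | O=C1C=C(OCC[Si](C)(C)C)C1=O | intermediate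
6 | pyromeconic acid (3-hydroxy-4H-pyran-4-one) | O=c1ccocc1O | starting material
7 | 2-bromo-3-hydroxy-4H-pyran-4-one | O=c1ccoc(Br)c1O | intermediate
8 | prenyl bromide (1-bromo-3-methylbut-2-ene) | CC(C)=CCBr | starting material
9 | 2-bromo-3-[(3-methylbut-2-en-1-yl)oxy]-4H-pyran-4-one | O=c1ccoc(Br)c1OCC=C(C)C | intermediate
10 | 4-(4,4,5,5-tetramethyl-1,3,2-dioxaborolan-2-yl)phenol | CC1(C)OB(OC1(C)C)c1ccc(O)cc1 | starting material
11 | 4,4,5,5-tetramethyl-2-{4-[(3-methylbut-2-en-1-yl)oxy]phenyl}-1,3,2-dioxaborolane | CC(C)=CCOc1ccc(cc1)B1OC(C)(C)C(C)(C)O1 | intermediate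
12 | 3-[(3-methylbut-2-en-1-yl)oxy]-2-{4-[(3-methylbut-2-en-1-yl)oxy]phenyl}-4H-pyran-4-one | O=c1ccoc(-c2ccc(OCC=C(C)C)cc2)c1OCC=C(C)C | intermediate
13 | {5-[(3-methylbut-2-en-1-yl)oxy]-6-{4-[(3-methylbut-2-en-1-yl)oxy]phenyl}-4-oxo-4H-pyran-2-yl}lithium (not isolated) | [Li]c1cc(=O)c(OCC=C(C)C)c(-c2ccc(OCC=C(C)C)cc2)o1 | intermediate
14 | lithium alkoxide of the 4-hydroxy-4-(pyranon-2-yl)-3-[2-(trimethylsilyl)ethoxy]cyclobut-2-en-1-one (racemic, one enantiomer drawn; not isolated) | [Li]O[C@]1(c2cc(=O)c(OCC=C(C)C)c(-c3ccc(OCC=C(C)C)cc3)o2)C(=O)C=C1OCC[Si](C)(C)C | intermediate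
15 | 4-methoxy-4-{5-[(3-methylbut-2-en-1-yl)oxy]-6-{4-[(3-methylbut-2-en-1-yl)oxy]phenyl}-4-oxo-4H-pyran-2-yl}-3-[2-(trimethylsilyl)ethoxy]cyclobut-2-en-1-one (racemic, one enantiomer drawn) | CO[C@]1(c2cc(=O)c(OCC=C(C)C)c(-c3ccc(OCC=C(C)C)cc3)o2)C(=O)C=C1OCC[Si](C)(C)C | intermediate
16 | dienylketene: 4-methoxy-4-(pyranon-2-yl)-3-[2-(trimethylsilyl)ethoxy]buta-1,3-dien-1-one, pyranonyl cis to the ketene (not isolated) | O=C=C/C(OCC[Si](C)(C)C)=C(\c1cc(=O)c(OCC=C(C)C)c(-c2ccc(OCC=C(C)C)cc2)o1)OC | intermediate
17 | 8-methoxy-3-[(3-methylbut-2-en-1-yl)oxy]-2-{4-[(3-methylbut-2-en-1-yl)oxy]phenyl}-7-[2-(trimethylsilyl)ethoxy]-4aH-chromene-4,5-dione (racemic, one enantiomer drawn; not isolated) | COC1=C2OC(-c3ccc(OCC=C(C)C)cc3)=C(OCC=C(C)C)C(=O)[C@@H]2C(=O)C=C1OCC[Si](C)(C)C | intermediate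
18 | 5-hydroxy-8-methoxy-3-[(3-methylbut-2-en-1-yl)oxy]-2-{4-[(3-methylbut-2-en-1-yl)oxy]phenyl}-7-[2-(trimethylsilyl)ethoxy]-4H-chromen-4-one | COc1c(OCC[Si](C)(C)C)cc(O)c2c(=O)c(OCC=C(C)C)c(-c3ccc(OCC=C(C)C)cc3)oc12 | intermediate
19 | 5,7-dihydroxy-8-methoxy-3,4'-diprenyloxyflavone | COc1c(O)cc(O)c2c(=O)c(OCC=C(C)C)c(-c3ccc(OCC=C(C)C)cc3)oc12 | target

Total step count: 10.
Longest linear sequence: 6 steps (steps 1, 2, 3, 8, 9, 10 or steps 4, 5, 7, 8, 9, 10).

Steps most likely to fail

1. Step 8. The deprotonation may occur at C5 instead of C6. The lithiated pyranone may attack unreacted 12 before it meets the cyclobutenedione. Addition to 5 may go in the conjugate sense instead of to the carbonyl. Surplus methyl triflate may methylate the pyranone carbonyl oxygen. Fallback: setting out from 12, zincation with TMPZnCl·LiCl (THF, 25 °C), a milder amide base of the kind that metalates chromones next to the ring oxygen, should give the pyranon-6-ylzinc chloride F1 (not isolated). Its iodinolysis (I2, THF, −20 °C) should give the 6-iodopyranone F2, which can be purified and its regiochemistry confirmed. Iodine–lithium exchange (n-BuLi, THF, −100 °C) then generates the lithiopyranone free of amine and of unmetalated pyranone, and the route is rejoined at 13.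

2. Step 9. The ring may open too slowly or with the methoxy group turning inward. The ketene may then be lost to dimerisation or to traces of nucleophile before it closes, and prolonged heating invites a sigmatropic shift of a prenyl group. Fallback: setting out from lithium alkoxide 14, a quench with aqueous NH4Cl in place of methyl triflate should give the 4-hydroxycyclobutenone carbinol F3, whose free hydroxyl is the strongest outward-rotating donor. Heating it in toluene under argon should give the 5,8-dihydroxyflavone hydroquinone F4. Its 8-hydroxyl, the only phenol not hydrogen-bonded to the C4 carbonyl, is then methylated selectively (Me3SiCHN2, i-Pr2NEt, MeOH–MeCN, rt, argon), and the route is rejoined at 18.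

3. Step 3. The remaining silylethyl group may be lost during the acidic rearrangement (β-silyl fragmentation of the protonated vinylogous ester), or the hydride may reduce twice. Fallback: setting out from 2, monoalcoholysis (Me3SiCH2CH2OH, 1.0 equiv, 2,6-lutidine, CH2Cl2, −78 °C) should give the chloro monoester 3-chloro-4-[2-(trimethylsilyl)ethoxy]cyclobut-3-ene-1,2-dione F5. Acid-free hydrodechlorination of this vinylogous acid chloride (Bu3SnH, Pd(PPh3)4 cat., toluene, rt), the counterpart of the palladium-catalysed reduction of acid chlorides to aldehydes, should then give the cyclobutenedione, and the route is rejoined at 5.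

Further compounds
F1 | step 8 | {5-[(3-methylbut-2-en-1-yl)oxy]-6-{4-[(3-methylbut-2-en-1-yl)oxy]phenyl}-4-oxo-4H-pyran-2-yl}zinc chloride (not isolated) | Cl[Zn]c1cc(=O)c(OCC=C(C)C)c(-c2ccc(OCC=C(C)C)cc2)o1
F2 | step 8 | 6-iodo-3-[(3-methylbut-2-en-1-yl)oxy]-2-{4-[(3-methylbut-2-en-1-yl)oxy]phenyl}-4H-pyran-4-one | O=c1cc(I)oc(-c2ccc(OCC=C(C)C)cc2)c1OCC=C(C)C
F3 | step 9 | 4-hydroxy-4-{5-[(3-methylbut-2-en-1-yl)oxy]-6-{4-[(3-methylbut-2-en-1-yl)oxy]phenyl}-4-oxo-4H-pyran-2-yl}-3-[2-(trimethylsilyl)ethoxy]cyclobut-2-en-1-one (racemic, one enantiomer drawn) | O[C@]1(c2cc(=O)c(OCC=C(C)C)c(-c3ccc(OCC=C(C)C)cc3)o2)C(=O)C=C1OCC[Si](C)(C)C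
F4 | step 9 | 5,8-dihydroxy-3-[(3-methylbut-2-en-1-yl)oxy]-2-{4-[(3-methylbut-2-en-1-yl)oxy]phenyl}-7-[2-(trimethylsilyl)ethoxy]-4H-chromen-4-one | Oc1c(OCC[Si](C)(C)C)cc(O)c2c(=O)c(OCC=C(C)C)c(-c3ccc(OCC=C(C)C)cc3)oc12
F5 | step 3 | 3-chloro-4-[2-(trimethylsilyl)ethoxy]cyclobut-3-ene-1,2-dione | O=C1C(=O)C(OCC[Si](C)(C)C)=C1Cl
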